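The constants were drawn at random within sensible limits, and the outcome is calculated.

A small charge of E is best spent knowing how much of it stands bound when I stop, so I reckon that first.

    E + G → E.G (k1 = 4.46 /M/s)
    G ⇌ Z, rate k2*([G] - [Z]/K2) per volume of the first phase (K2 = 2.21, k2 = 0.0411 /s)
    2 G → G2 (k3 = 1.43 /M/s)
    E.G ⇌ Q, rate k4*([E.G] - [Q]/K4) per volume of the first phase (K4 = 3.12, k4 = 0.0511 /s)
    E.G → J (k5 = 0.0117 /s)
    E → L (k6 = 3.39 × 10⁻⁴ /s)

E 0.059 M; Z 4.00 equiv; time 4.0 min; volume of the second phase over the first 1.0

1. the E.G and Q together standing at 4.0 min, as a percentage of the E charged
2. part of the E charged that has reacted at 4.0 min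

- what is said of E.G includes Q
- where a step has two of a species, its rate is k times that concentration squared, and two are used at each turn
- in the second phase: Z, Q; everything else is in the first
- charges count per volume of the first phase; a concentration in a rate is the amount of a species over the volume of its own phase; every rate counts per litre of the first phase
- run time (flask): 4.0 min

Turned round, a tenth of E still standing at 4.0 min asks for a mean c G below 0.00215 M. But Z starts by releasing G at 0.00439 M/s, which is one E's worth in about 13.4 s, far shorter than the run, and with E's uptake left aside, that starting release balances the return to Z and the loss to G2 at a c G of 0.0326 M, well above that mark, so I commit to a conversion of about 100%.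

The E.G and Q then form one pool, with Q as its resting state. E.G leaves the first phase at 0.0511 /s and 0.0117 /s together, while Q returns at 0.0164 /s, and the slower root of that pair is a drain constant of 0.00250 /s, slower than 0.0117 /s. In logarithms, the pool loses one power of ten in 15.3 min, the decade time of the pool. A fast early loss leaves a share 0.876 on that line, so from the capture onward I reckon 49.7% standing at 4.0 min. A pool down to a tenth by then asks for 0.009583 /s, which is 3.83 times the drain constant, so this flask stands well away from that outcome.

The forecast gives 50% and 100%, the first of these since the pool “drains to J only slowly”.

The flask gives 50.0% and >99.9%. Left until 15 min, the flask has 0.719 of a decade time more to run beyond 4.0 min, so from 50.0% I reckon 9.57% still standing in that neighbouring flask. It reads 9.60%, and J there holds 89.8% of the E charged.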